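The ten-membered carbocycle is cut at C7–C8, the bond between the β-carbon of the butenolide ring and the C8 carbinol. One intramolecular Nozaki–Hiyama–Kishi coupling of a C7 alkenyl iodide with a C8 aldehyde forms this bond, closes the ring and creates the C8 stereocentre. The step exploits that C8 is an allylic carbinol on C7 of the C7=C11 γ-lactone ring. The precursor is an open chain: a 4-iodo-3-(silyloxymethyl)butenolide whose C6 side chain holds both cis-epoxides, set by two Sharpless epoxidations of Z-allylic alcohols, and ends in the C8 aldehyde. The butenolide is annulated onto a C6 epoxy aldehyde with a magnesium carbenoid.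

Key step: step 20

Remark: germacrane numbering is used throughout (C1–C10 chain or ring, C11–C13 lactone carbons, C14 and C15 the methyls on C10 and C4); the target is 1S,4S,5R,6R,8R,10R with both epoxides cis, so each epoxide is made from a Z-trisubstituted allylic alcohol.

Step 1
Reactants: 1 but-3-yn-1-ol
Product: 2 1-[(but-3-yn-1-yloxy)methyl]-4-methoxybenzene
Conditions: NaH, 4-methoxybenzyl chloride, Bu4NI (cat.), THF/DMF, 0 °C → rt
Reagents that add atoms: 4-methoxybenzyl chloride, COc1ccc(CCl)cc1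
Why: Williamson ether synthesis puts a PMB ether on the future C8 oxygen, a group that can later be removed oxidatively in the presence of epoxides, a silyl ether and an alkenyl iodide.

Step 2
Reactants: 2 1-[(but-3-yn-1-yloxy)methyl]-4-methoxybenzene
Product: 4 methyl 5-[(4-methoxybenzyl)oxy]pent-2-ynoate, via lithium acetylide 3 (not isolated)
Conditions: n-BuLi, THF, −78 °C; then ClCO2Me, −78 → 0 °C
Reagents that add atoms: methyl chloroformate, COC(=O)Cl
Why: Deprotonation of the terminal alkyne and acylation of the acetylide with a chloroformate is the standard ynoate synthesis; the ester carbon becomes C2.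

Step 3
Reactants: 4 methyl 5-[(4-methoxybenzyl)oxy]pent-2-ynoate
Product: 5 methyl (2Z)-5-[(4-methoxybenzyl)oxy]-3-methylpent-2-enoate
Conditions: Me2CuLi (from MeLi and CuI), THF, −78 °C; quench at −78 °C with aq. NH4Cl
Reagents that add atoms: lithium dimethylcuprate, [Li+].C[Cu-]C
Why: Syn carbocupration of the ynoate (conjugate addition of the Gilman reagent) with cold protonation places the new C14 methyl and H1 cis, so the C9 chain and the ester are cis (Z), the geometry a cis-epoxide needs.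

Step 4
Reactants: 5 methyl (2Z)-5-[(4-methoxybenzyl)oxy]-3-methylpent-2-enoate
Product: 6 (2Z)-5-[(4-methoxybenzyl)oxy]-3-methylpent-2-en-1-ol
Conditions: i-Bu2AlH, CH2Cl2, −78 °C
Reagents that add atoms: none
Why: 1,2-Reduction of the enoate by the aluminium hydride gives the allylic alcohol without change of the alkene geometry.

Step 5
Reactants: 6 (2Z)-5-[(4-methoxybenzyl)oxy]-3-methylpent-2-en-1-ol
Product: 7 [(2S,3R)-3-{2-[(4-methoxybenzyl)oxy]ethyl}-3-methyloxiran-2-yl]methanol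
Conditions: Ti(OiPr)4, L-(+)-diethyl tartrate, t-BuOOH, 4 Å molecular sieves, CH2Cl2, −20 °C
Reagents that add atoms: tert-butyl hydroperoxide, CC(C)(C)OO
Why: Sharpless asymmetric epoxidation; with the L-(+)-tartrate the titanium-bound peroxide is delivered to the face that gives the (2S,3R) epoxy alcohol from a 3,3-disubstituted Z-allylic alcohol, which sets C1 (S) and C10 (R), and the Z geometry makes the epoxide cis.

Step 6
Reactants: 7 [(2S,3R)-3-{2-[(4-methoxybenzyl)oxy]ethyl}-3-methyloxiran-2-yl]methanol, 8 trimethyl(prop-1-yn-1-yl)silane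
Product: 11 (2R,3S)-2-{2-[(4-methoxybenzyl)oxy]ethyl}-2-methyl-3-[4-(trimethylsilyl)but-3-yn-1-yl]oxirane, via lithiated silylpropyne 9 (not isolated), via epoxy triflate 10 (not isolated)
Conditions: Tf2O, 2,6-lutidine, CH2Cl2, −78 °C; then 9 (from 8 and n-BuLi, THF, −78 °C), −78 → −40 °C
Reagents that add atoms: none
Why: SN2 alkylation of the propargylic carbanion by the primary triflate forms C2–C3; a sulfonate is used because a 2,3-epoxy halide would fragment by halogen–metal exchange, and the hindered trisubstituted epoxide is not opened at this temperature.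

Step 7
Reactants: 11 (2R,3S)-2-{2-[(4-methoxybenzyl)oxy]ethyl}-2-methyl-3-[4-(trimethylsilyl)but-3-yn-1-yl]oxirane
Product: 12 (2R,3S)-3-(but-3-yn-1-yl)-2-{2-[(4-methoxybenzyl)oxy]ethyl}-2-methyloxirane
Conditions: K2CO3 (cat.), MeOH, rt
Reagents that add atoms: none
Why: Base-catalysed methanolysis of the alkynylsilane (protodesilylation) frees the terminal alkyne and leaves the epoxide untouched.

Step 8
Reactants: 12 (2R,3S)-3-(but-3-yn-1-yl)-2-{2-[(4-methoxybenzyl)oxy]ethyl}-2-methyloxirane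
Product: 14 methyl 5-[(2S,3R)-3-{2-[(4-methoxybenzyl)oxy]ethyl}-3-methyloxiran-2-yl]pent-2-ynoate, via lithium acetylide 13 (not isolated)
Conditions: n-BuLi, THF, −78 °C; then ClCO2Me, −78 → −20 °C
Reagents that add atoms: methyl chloroformate, COC(=O)Cl
Why: Acetylide acylation as in step 2; at −78 °C the alkyne C–H is removed much faster than the trisubstituted epoxide is attacked, and the ester carbon becomes C6.

Step 9
Reactants: 14 methyl 5-[(2S,3R)-3-{2-[(4-methoxybenzyl)oxy]ethyl}-3-methyloxiran-2-yl]pent-2-ynoate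
Product: 15 methyl (2Z)-5-[(2S,3R)-3-{2-[(4-methoxybenzyl)oxy]ethyl}-3-methyloxiran-2-yl]-3-methylpent-2-enoate
Conditions: Me2CuLi (from MeLi and CuI), THF, −78 °C; quench at −78 °C with aq. NH4Cl
Reagents that add atoms: lithium dimethylcuprate, [Li+].C[Cu-]C
Why: Second syn carbocupration of an ynoate; the C15 methyl and H5 become cis, so C3 and C6 are cis (Z), and the cuprate does not open the trisubstituted epoxide at −78 °C.

Step 10
Reactants: 15 methyl (2Z)-5-[(2S,3R)-3-{2-[(4-methoxybenzyl)oxy]ethyl}-3-methyloxiran-2-yl]-3-methylpent-2-enoate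
Product: 16 (2Z)-5-[(2S,3R)-3-{2-[(4-methoxybenzyl)oxy]ethyl}-3-methyloxiran-2-yl]-3-methylpent-2-en-1-ol
Conditions: i-Bu2AlH, CH2Cl2, −78 °C
Reagents that add atoms: none
Why: 1,2-Reduction of the enoate with the aluminium hydride at low temperature gives the Z-allylic alcohol and spares the epoxide.

Step 11
Reactants: 16 (2Z)-5-[(2S,3R)-3-{2-[(4-methoxybenzyl)oxy]ethyl}-3-methyloxiran-2-yl]-3-methylpent-2-en-1-ol
Product: 17 [(2R,3S)-3-{2-[(2S,3R)-3-{2-[(4-methoxybenzyl)oxy]ethyl}-3-methyloxiran-2-yl]ethyl}-3-methyloxiran-2-yl]methanol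
Conditions: Ti(OiPr)4, D-(−)-diethyl tartrate, t-BuOOH, 4 Å molecular sieves, CH2Cl2, −20 °C
Reagents that add atoms: tert-butyl hydroperoxide, CC(C)(C)OO
Why: Sharpless asymmetric epoxidation with the D-(−)-tartrate delivers oxygen to the face opposite to that of step 5 and gives the (2R,3S) epoxy alcohol, i.e. C4 (S) and C5 (R); reagent control overrides the remote epoxide, and material of the wrong hand from step 5 becomes a separable diastereomer.

Step 12
Reactants: 17 [(2R,3S)-3-{2-[(2S,3R)-3-{2-[(4-methoxybenzyl)oxy]ethyl}-3-methyloxiran-2-yl]ethyl}-3-methyloxiran-2-yl]methanol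
Product: 18 (2S,3S)-3-{2-[(2S,3R)-3-{2-[(4-methoxybenzyl)oxy]ethyl}-3-methyloxiran-2-yl]ethyl}-3-methyloxirane-2-carbaldehyde
Conditions: TEMPO (cat.), PhI(OAc)2, CH2Cl2, rt
Reagents that add atoms: none
Why: Oxoammonium-mediated oxidation of the primary epoxy alcohol stops at the aldehyde under nearly neutral conditions, so C5 is not epimerised (its descriptor changes only because the formyl group gains priority).

Step 13
Reactants: 19 ethyl 2-(hydroxymethyl)prop-2-enoate
Product: 20 ethyl 2-({[tert-butyl(dimethyl)silyl]oxy}methyl)prop-2-enoate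
Conditions: TBSCl, imidazole, DMF, rt
Reagents that add atoms: tert-butyldimethylsilyl chloride, CC(C)(C)[Si](C)(C)Cl
Why: Silylation of the primary alcohol protects the future C13 oxygen as a TBS ether that survives ozonolysis, Grignard reagents and the chromium-mediated ring closure.

Step 14
Reactants: 20 ethyl 2-({[tert-butyl(dimethyl)silyl]oxy}methyl)prop-2-enoate
Product: 22 ethyl 3-{[tert-butyl(dimethyl)silyl]oxy}-2-oxopropanoate, via ozonide 21 (not isolated)
Conditions: O3, CH2Cl2, −78 °C; then Me2S, −78 °C → rt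
Reagents that add atoms: ozone, [O-][O+]=O
Why: Ozonolysis with reductive work-up cleaves the 1,1-disubstituted alkene and leaves the α-keto ester.

Step 15
Reactants: 22 ethyl 3-{[tert-butyl(dimethyl)silyl]oxy}-2-oxopropanoate
Product: 23 ethyl 3,3-dibromo-2-({[tert-butyl(dimethyl)silyl]oxy}methyl)prop-2-enoate
Conditions: CBr4, PPh3, CH2Cl2, 0 °C → rt
Reagents that add atoms: carbon tetrabromide, BrC(Br)(Br)Br
Why: Ramirez dibromo-olefination (Wittig-type reaction of the dibromomethylene ylide) works on the activated ketone of an α-keto ester and gives the β,β-dibromoacrylate.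

Step 16
Reactants: 18 (2S,3S)-3-{2-[(2S,3R)-3-{2-[(4-methoxybenzyl)oxy]ethyl}-3-methyloxiran-2-yl]ethyl}-3-methyloxirane-2-carbaldehyde, 23 ethyl 3,3-dibromo-2-({[tert-butyl(dimethyl)silyl]oxy}methyl)prop-2-enoate
Product: 25 (5S)-4-bromo-3-({[tert-butyl(dimethyl)silyl]oxy}methyl)-5-[(2R,3S)-3-{2-[(2S,3R)-3-{2-[(4-methoxybenzyl)oxy]ethyl}-3-methyloxiran-2-yl]ethyl}-3-methyloxiran-2-yl]furan-2(5H)-one, via magnesium carbenoid 24 (not isolated)
Conditions: 23, i-PrMgCl, Et2O, −78 °C; then 18, −78 → 0 °C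
Reagents that add atoms: none
Why: Bromine–magnesium exchange occurs at the bromine cis to the ester, where the carbonyl chelates magnesium, and the alkenylmagnesium carbenoid adds to the aldehyde, after which the alkoxide lactonises onto the cis ester (carbonyl addition–lactonisation) to form C6–C7 and the butenolide; C6 is set by Felkin–Anh attack anti to the C5–O bond of the cis-epoxy aldehyde, which should give the erythro (5S) lactone.

Step 17
Reactants: 25 (5S)-4-bromo-3-({[tert-butyl(dimethyl)silyl]oxy}methyl)-5-[(2R,3S)-3-{2-[(2S,3R)-3-{2-[(4-methoxybenzyl)oxy]ethyl}-3-methyloxiran-2-yl]ethyl}-3-methyloxiran-2-yl]furan-2(5H)-one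
Product: 27 (5S)-3-({[tert-butyl(dimethyl)silyl]oxy}methyl)-4-iodo-5-[(2R,3S)-3-{2-[(2S,3R)-3-{2-[(4-methoxybenzyl)oxy]ethyl}-3-methyloxiran-2-yl]ethyl}-3-methyloxiran-2-yl]furan-2(5H)-one, via alkenylstannane 26 (not isolated)
Conditions: Me3SnSnMe3, Pd(PPh3)4 (cat.), toluene, 90 °C; then I2, CH2Cl2, 0 °C
Reagents that add atoms: iodine, II
Why: Stille-type stannylation of the activated alkenyl bromide by zerovalent palladium and the ditin, then iododestannylation with retention, exchanges bromine for the more reactive iodine under neutral conditions that leave C6 and the epoxides alone.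

Step 18
Reactants: 27 (5S)-3-({[tert-butyl(dimethyl)silyl]oxy}methyl)-4-iodo-5-[(2R,3S)-3-{2-[(2S,3R)-3-{2-[(4-methoxybenzyl)oxy]ethyl}-3-methyloxiran-2-yl]ethyl}-3-methyloxiran-2-yl]furan-2(5H)-one
Product: 28 (5S)-3-({[tert-butyl(dimethyl)silyl]oxy}methyl)-5-[(2R,3S)-3-{2-[(2S,3R)-3-(2-hydroxyethyl)-3-methyloxiran-2-yl]ethyl}-3-methyloxiran-2-yl]-4-iodofuran-2(5H)-one
Conditions: DDQ, CH2Cl2/pH 7 buffer, 0 °C → rt
Reagents that add atoms: none
Why: Oxidative cleavage of the PMB ether by DDQ (hydride abstraction, hydrolysis of the oxocarbenium ion) frees the C8 hydroxyl and spares the TBS ether, the epoxides and the alkenyl iodide.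

Step 19
Reactants: 28 (5S)-3-({[tert-butyl(dimethyl)silyl]oxy}methyl)-5-[(2R,3S)-3-{2-[(2S,3R)-3-(2-hydroxyethyl)-3-methyloxiran-2-yl]ethyl}-3-methyloxiran-2-yl]-4-iodofuran-2(5H)-one
Product: 29 (5S)-3-({[tert-butyl(dimethyl)silyl]oxy}methyl)-4-iodo-5-[(2R,3S)-3-methyl-3-{2-[(2S,3R)-3-methyl-3-(2-oxoethyl)oxiran-2-yl]ethyl}oxiran-2-yl]furan-2(5H)-one
Conditions: Dess–Martin periodinane, NaHCO3, CH2Cl2, 0 °C → rt; used at once
Reagents that add atoms: none
Why: Dess–Martin oxidation of the primary alcohol under bicarbonate buffering gives the β,γ-epoxy aldehyde without the base that would cause β-elimination of the epoxide.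

Step 20
Reactants: 29 (5S)-3-({[tert-butyl(dimethyl)silyl]oxy}methyl)-4-iodo-5-[(2R,3S)-3-methyl-3-{2-[(2S,3R)-3-methyl-3-(2-oxoethyl)oxiran-2-yl]ethyl}oxiran-2-yl]furan-2(5H)-one
Product: 30 (1S,4S,5R,6R,8R,10R)-13-{[tert-butyl(dimethyl)silyl]oxy}-8-hydroxy-1,10:4,5-diepoxygermacr-7(11)-en-12,6-olide
Conditions: CrCl2 (excess), NiCl2 (cat.), degassed DMSO/THF, rt, slow addition of 29 to about 2 mM
Reagents that add atoms: none
Why: Divalent chromium reduces NiCl2 to zerovalent nickel, which inserts into the electron-poor C7–I bond; the alkenylnickel species passes its organic group to trivalent chromium, and the alkenylchromium reagent adds to the C8 aldehyde to give the chromium alkoxide of 30. The closest known reaction type is the intramolecular Nozaki–Hiyama–Kishi coupling of β-iodo enoates with aldehydes to medium and large rings. The ten-membered carbocycle closes in a 10-exo-trig mode, C7 attacking the carbonyl carbon C8 with the oxygen left outside the ring. The C8 stereocentre is set under substrate control in the cyclic transition state: the planar butenolide, the C6 stereocentre next to C7 and the two cis-epoxides fix the fold of the tether, and attack on the aldehyde face that keeps the bulky chromium alkoxide on the outside of the ring should give the 8R carbinol. The step needs chemoselective activation of C7–I beside lactone, silyl ether and epoxides, ring closure in preference to oligomerisation or protodeiodination, and survival of the β,γ-epoxy aldehyde; the non-basic, carbonyl-selective chromium reagent, the high reactivity of the iodide towards nickel and high dilution secure these.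

Step 21
Reactants: 30 (1S,4S,5R,6R,8R,10R)-13-{[tert-butyl(dimethyl)silyl]oxy}-8-hydroxy-1,10:4,5-diepoxygermacr-7(11)-en-12,6-olide, 31 (2E)-2-methylbut-2-enoyl chloride
Product: 32 (1S,4S,5R,6R,8R,10R)-13-{[tert-butyl(dimethyl)silyl]oxy}-8-{[(2E)-2-methylbut-2-enoyl]oxy}-1,10:4,5-diepoxygermacr-7(11)-en-12,6-olide
Conditions: pyridine, DMAP (cat.), CH2Cl2, 0 °C → rt
Reagents that add atoms: none
Why: DMAP-catalysed acylation of the secondary alcohol breaks no bond at C8, so its configuration is retained, and the tiglate keeps its stable E geometry.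

Step 22
Reactants: 32 (1S,4S,5R,6R,8R,10R)-13-{[tert-butyl(dimethyl)silyl]oxy}-8-{[(2E)-2-methylbut-2-enoyl]oxy}-1,10:4,5-diepoxygermacr-7(11)-en-12,6-olide
Product: 33 (1S,4S,5R,6R,8R,10R)-13-hydroxy-8-{[(2E)-2-methylbut-2-enoyl]oxy}-1,10:4,5-diepoxygermacr-7(11)-en-12,6-olide
Conditions: HF·pyridine, excess pyridine, THF, 0 °C → rt
Reagents that add atoms: none
Why: Buffered fluoride desilylation removes the primary TBS group without the basic conditions that would cause acyl migration from O8 to O13 or deprotonation at C6 of the butenolide.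

Step 23
Reactants: 33 (1S,4S,5R,6R,8R,10R)-13-hydroxy-8-{[(2E)-2-methylbut-2-enoyl]oxy}-1,10:4,5-diepoxygermacr-7(11)-en-12,6-olide
Product: 34 (1S,4S,5R,6R,8R,10R)-13-acetoxy-8-{[(2E)-2-methylbut-2-enoyl]oxy}-1,10:4,5-diepoxygermacr-7(11)-en-12,6-olide
Conditions: Ac2O, pyridine, DMAP (cat.), CH2Cl2, 0 °C
Reagents that add atoms: acetic anhydride, CC(=O)OC(C)=O
Why: Acetylation of the primary allylic alcohol under mild nucleophilic catalysis completes the target without touching any stereocentre.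

Compound list
1 | but-3-yn-1-ol | C#CCCO | starting material
2 | 1-[(but-3-yn-1-yloxy)methyl]-4-methoxybenzene | C#CCCOCc1ccc(OC)cc1 | intermediate
3 | lithium acetylide of 2 | [Li]C#CCCOCc1ccc(OC)cc1 | intermediate
4 | methyl 5-[(4-methoxybenzyl)oxy]pent-2-ynoate | COC(=O)C#CCCOCc1ccc(OC)cc1 | intermediate
5 | methyl (2Z)-5-[(4-methoxybenzyl)oxy]-3-methylpent-2-enoate | COC(=O)/C=C(/C)CCOCc1ccc(OC)cc1 | intermediate
6 | (2Z)-5-[(4-methoxybenzyl)oxy]-3-methylpent-2-en-1-ol | OC/C=C(/C)CCOCc1ccc(OC)cc1 | intermediate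
7 | [(2S,3R)-3-{2-[(4-methoxybenzyl)oxy]ethyl}-3-methyloxiran-2-yl]methanol | COc1ccc(COCC[C@@]2(C)O[C@H]2CO)cc1 | intermediate
8 | trimethyl(prop-1-yn-1-yl)silane | CC#C[Si](C)(C)C | starting material
9 | (3-lithioprop-1-yn-1-yl)trimethylsilane | [Li]CC#C[Si](C)(C)C | intermediate
10 | [(2S,3R)-3-{2-[(4-methoxybenzyl)oxy]ethyl}-3-methyloxiran-2-yl]methyl trifluoromethanesulfonate | COc1ccc(COCC[C@@]2(C)O[C@H]2COS(=O)(=O)C(F)(F)F)cc1 | intermediate
11 | (2R,3S)-2-{2-[(4-methoxybenzyl)oxy]ethyl}-2-methyl-3-[4-(trimethylsilyl)but-3-yn-1-yl]oxirane | COc1ccc(COCC[C@@]2(C)O[C@H]2CCC#C[Si](C)(C)C)cc1 | intermediate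
12 | (2R,3S)-3-(but-3-yn-1-yl)-2-{2-[(4-methoxybenzyl)oxy]ethyl}-2-methyloxirane | COc1ccc(COCC[C@@]2(C)O[C@H]2CCC#C)cc1 | intermediate
13 | lithium acetylide of 12 | COc1ccc(COCC[C@@]2(C)O[C@H]2CCC#C[Li])cc1 | intermediate
14 | methyl 5-[(2S,3R)-3-{2-[(4-methoxybenzyl)oxy]ethyl}-3-methyloxiran-2-yl]pent-2-ynoate | COc1ccc(COCC[C@@]2(C)O[C@H]2CCC#CC(=O)OC)cc1 | intermediate
15 | methyl (2Z)-5-[(2S,3R)-3-{2-[(4-methoxybenzyl)oxy]ethyl}-3-methyloxiran-2-yl]-3-methylpent-2-enoate | COc1ccc(COCC[C@@]2(C)O[C@H]2CC/C(C)=C\C(=O)OC)cc1 | intermediate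
16 | (2Z)-5-[(2S,3R)-3-{2-[(4-methoxybenzyl)oxy]ethyl}-3-methyloxiran-2-yl]-3-methylpent-2-en-1-ol | COc1ccc(COCC[C@@]2(C)O[C@H]2CC/C(C)=C\CO)cc1 | intermediate
17 | [(2R,3S)-3-{2-[(2S,3R)-3-{2-[(4-methoxybenzyl)oxy]ethyl}-3-methyloxiran-2-yl]ethyl}-3-methyloxiran-2-yl]methanol | COc1ccc(COCC[C@@]2(C)O[C@H]2CC[C@]2(C)O[C@@H]2CO)cc1 | intermediate
18 | (2S,3S)-3-{2-[(2S,3R)-3-{2-[(4-methoxybenzyl)oxy]ethyl}-3-methyloxiran-2-yl]ethyl}-3-methyloxirane-2-carbaldehyde | COc1ccc(COCC[C@@]2(C)O[C@H]2CC[C@]2(C)O[C@@H]2C=O)cc1 | intermediate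
19 | ethyl 2-(hydroxymethyl)prop-2-enoate | C=C(CO)C(=O)OCC | starting material
20 | ethyl 2-({[tert-butyl(dimethyl)silyl]oxy}methyl)prop-2-enoate | C=C(CO[Si](C)(C)C(C)(C)C)C(=O)OCC | intermediate
21 | ethyl 3-({[tert-butyl(dimethyl)silyl]oxy}methyl)-1,2,4-trioxolane-3-carboxylate (ozonide of 20) | CCOC(=O)C1(CO[Si](C)(C)C(C)(C)C)OCOO1 | intermediate
22 | ethyl 3-{[tert-butyl(dimethyl)silyl]oxy}-2-oxopropanoate | CCOC(=O)C(=O)CO[Si](C)(C)C(C)(C)C | intermediate
23 | ethyl 3,3-dibromo-2-({[tert-butyl(dimethyl)silyl]oxy}methyl)prop-2-enoate | CCOC(=O)C(CO[Si](C)(C)C(C)(C)C)=C(Br)Br | intermediate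
24 | ethyl (2E)-3-bromo-3-(chloromagnesio)-2-({[tert-butyl(dimethyl)silyl]oxy}methyl)prop-2-enoate (magnesium cis to the ester) | CCOC(=O)/C(CO[Si](C)(C)C(C)(C)C)=C(/Br)[Mg]Cl | intermediate
25 | (5S)-4-bromo-3-({[tert-butyl(dimethyl)silyl]oxy}methyl)-5-[(2R,3S)-3-{2-[(2S,3R)-3-{2-[(4-methoxybenzyl)oxy]ethyl}-3-methyloxiran-2-yl]ethyl}-3-methyloxiran-2-yl]furan-2(5H)-one | COc1ccc(COCC[C@@]2(C)O[C@H]2CC[C@]2(C)O[C@@H]2[C@@H]2OC(=O)C(CO[Si](C)(C)C(C)(C)C)=C2Br)cc1 | intermediate
26 | (5S)-3-({[tert-butyl(dimethyl)silyl]oxy}methyl)-5-[(2R,3S)-3-{2-[(2S,3R)-3-{2-[(4-methoxybenzyl)oxy]ethyl}-3-methyloxiran-2-yl]ethyl}-3-methyloxiran-2-yl]-4-(trimethylstannyl)furan-2(5H)-one | COc1ccc(COCC[C@@]2(C)O[C@H]2CC[C@]2(C)O[C@@H]2[C@@H]2OC(=O)C(CO[Si](C)(C)C(C)(C)C)=C2[Sn](C)(C)C)cc1 | intermediate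
27 | (5S)-3-({[tert-butyl(dimethyl)silyl]oxy}methyl)-4-iodo-5-[(2R,3S)-3-{2-[(2S,3R)-3-{2-[(4-methoxybenzyl)oxy]ethyl}-3-methyloxiran-2-yl]ethyl}-3-methyloxiran-2-yl]furan-2(5H)-one | COc1ccc(COCC[C@@]2(C)O[C@H]2CC[C@]2(C)O[C@@H]2[C@@H]2OC(=O)C(CO[Si](C)(C)C(C)(C)C)=C2I)cc1 | intermediate
28 | (5S)-3-({[tert-butyl(dimethyl)silyl]oxy}methyl)-5-[(2R,3S)-3-{2-[(2S,3R)-3-(2-hydroxyethyl)-3-methyloxiran-2-yl]ethyl}-3-methyloxiran-2-yl]-4-iodofuran-2(5H)-one | OCC[C@@]1(C)O[C@H]1CC[C@]1(C)O[C@@H]1[C@@H]1OC(=O)C(CO[Si](C)(C)C(C)(C)C)=C1I | intermediate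
29 | (5S)-3-({[tert-butyl(dimethyl)silyl]oxy}methyl)-4-iodo-5-[(2R,3S)-3-methyl-3-{2-[(2S,3R)-3-methyl-3-(2-oxoethyl)oxiran-2-yl]ethyl}oxiran-2-yl]furan-2(5H)-one | O=CC[C@@]1(C)O[C@H]1CC[C@]1(C)O[C@@H]1[C@@H]1OC(=O)C(CO[Si](C)(C)C(C)(C)C)=C1I | intermediate
30 | (1S,4S,5R,6R,8R,10R)-13-{[tert-butyl(dimethyl)silyl]oxy}-8-hydroxy-1,10:4,5-diepoxygermacr-7(11)-en-12,6-olide | O[C@@H]1C[C@@]2(C)O[C@H]2CC[C@]2(C)O[C@@H]2[C@@H]2OC(=O)C(CO[Si](C)(C)C(C)(C)C)=C21 | intermediate
31 | (2E)-2-methylbut-2-enoyl chloride (tigloyl chloride) | C/C=C(\C)C(Cl)=O | starting material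
32 | (1S,4S,5R,6R,8R,10R)-13-{[tert-butyl(dimethyl)silyl]oxy}-8-{[(2E)-2-methylbut-2-enoyl]oxy}-1,10:4,5-diepoxygermacr-7(11)-en-12,6-olide | C/C=C(\C)C(=O)O[C@@H]1C[C@@]2(C)O[C@H]2CC[C@]2(C)O[C@@H]2[C@@H]2OC(=O)C(CO[Si](C)(C)C(C)(C)C)=C21 | intermediate
33 | (1S,4S,5R,6R,8R,10R)-13-hydroxy-8-{[(2E)-2-methylbut-2-enoyl]oxy}-1,10:4,5-diepoxygermacr-7(11)-en-12,6-olide | C/C=C(\C)C(=O)O[C@@H]1C[C@@]2(C)O[C@H]2CC[C@]2(C)O[C@@H]2[C@@H]2OC(=O)C(CO)=C21 | intermediate
34 | (1S,4S,5R,6R,8R,10R)-13-acetoxy-8-{[(2E)-2-methylbut-2-enoyl]oxy}-1,10:4,5-diepoxygermacr-7(11)-en-12,6-olide (CNP0251711.3) | C/C=C(\C)C(=O)O[C@@H]1C[C@@]2(C)O[C@H]2CC[C@]2(C)O[C@@H]2[C@@H]2OC(=O)C(COC(C)=O)=C21 | target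

Total step count: 23.
Longest linear sequence: 20 steps (steps 1–12 and 16–23); steps 13–15 are a three-step branch that joins at step 16.

Steps most likely to fail

Step 20 (ring closure). The aldehyde may be attacked on the other face, so that the 8S carbinol predominates. The fallback sets out from 29: the same nickel/chromium closure would then deliver the 8-epi alcohol F1. Mitsunobu esterification of F1 with tiglic acid (PPh3, diisopropyl azodicarboxylate, toluene, 0 °C → rt) inverts C8 and installs the ester in one operation. The route is rejoined at 32.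

Step 16 (butenolide annulation). Chelation of magnesium by the epoxide oxygen may compete with the Felkin–Anh pathway and erode the facial selectivity at C6. The fallback sets out from 18 and fixes C6 by reduction instead of addition:
- Pinnick oxidation (NaClO2, NaH2PO4, 2-methylbut-2-ene, t-BuOH/H2O) would give the glycidic acid F2.
- Treatment with 2,2'-dipyridyl disulfide and PPh3 would give the S-(pyridin-2-yl) thioester F3.
- Acylation of carbenoid 24 with F3 at −78 °C would give the bromo keto ester F4.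
- Chelation-controlled reduction of this α,β-epoxy ketone with Zn(BH4)2 (Et2O, −30 °C) is the established way to erythro epoxy alcohols, and the zinc alkoxide would lactonise onto the cis ester.

The route is rejoined at 25.

Step 6 (C2–C3 alkylation). The epoxy triflate may undergo elimination or epoxide opening faster than substitution. The fallback sets out from 6 and joins the fragments before the epoxide exists:
- Appel bromination (CBr4, PPh3, CH2Cl2, 0 °C) would give the allylic bromide F5.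
- Alkylation of 9 with F5 would give the enyne F6.
- Reagent-controlled Shi epoxidation of the trisubstituted alkene with the ketone derived from L-fructose (KHSO5, K2CO3, MeCN/dimethoxymethane/buffer, 0 °C) should give the 1S,10R epoxide; this is the enantiomer of the usual D-fructose ketone, which would give the R configuration at the CH carbon.

The route is rejoined at 11.

Further compounds
F1 | step 20 | (1S,4S,5R,6R,8S,10R)-13-{[tert-butyl(dimethyl)silyl]oxy}-8-hydroxy-1,10:4,5-diepoxygermacr-7(11)-en-12,6-olide | O[C@H]1C[C@@]2(C)O[C@H]2CC[C@]2(C)O[C@@H]2[C@@H]2OC(=O)C(CO[Si](C)(C)C(C)(C)C)=C21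
F2 | step 16 | (2S,3S)-3-{2-[(2S,3R)-3-{2-[(4-methoxybenzyl)oxy]ethyl}-3-methyloxiran-2-yl]ethyl}-3-methyloxirane-2-carboxylic acid | COc1ccc(COCC[C@@]2(C)O[C@H]2CC[C@]2(C)O[C@@H]2C(=O)O)cc1
F3 | step 16 | S-(pyridin-2-yl) (2S,3S)-3-{2-[(2S,3R)-3-{2-[(4-methoxybenzyl)oxy]ethyl}-3-methyloxiran-2-yl]ethyl}-3-methyloxirane-2-carbothioate | COc1ccc(COCC[C@@]2(C)O[C@H]2CC[C@]2(C)O[C@@H]2C(=O)Sc2ccccn2)cc1
F4 | step 16 | ethyl (2E)-3-bromo-2-({[tert-butyl(dimethyl)silyl]oxy}methyl)-4-[(2S,3S)-3-{2-[(2S,3R)-3-{2-[(4-methoxybenzyl)oxy]ethyl}-3-methyloxiran-2-yl]ethyl}-3-methyloxiran-2-yl]-4-oxobut-2-enoate (ketone cis to the ester) | COc1ccc(COCC[C@@]2(C)O[C@H]2CC[C@]2(C)O[C@@H]2C(=O)/C(Br)=C(/CO[Si](C)(C)C(C)(C)C)C(=O)OCC)cc1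
F5 | step 6 | 1-({[(3Z)-5-bromo-3-methylpent-3-en-1-yl]oxy}methyl)-4-methoxybenzene | BrC/C=C(/C)CCOCc1ccc(OC)cc1
F6 | step 6 | {(5Z)-8-[(4-methoxybenzyl)oxy]-6-methyloct-5-en-1-yn-1-yl}trimethylsilane | COc1ccc(COCC/C(C)=C\CCC#C[Si](C)(C)C)cc1
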